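Compound numbers are those of the steps and the compound list below. TBS = tert-butyldimethylsilyl, Bn = benzyl.

## Analysis of the target

Target 26 is a 5,6,7,8-tetrahydroquinolin-4(1H)-one: ring A is a 4-pyridone and ring B a six-membered carbocycle fused to it at C4a–C8a. Every carbon of ring A carries a different group: methyl on C2, methoxy on C3, the carbonyl at C4, and the two fusion carbons. The only stereocentres are in ring B, C5 (S, carrying the 5-phenylpentyl chain) and C8 (R, a secondary alcohol). They stand 1,4 to each other, with the chain and the hydroxyl on the same face (cis). Each is bonded directly to ring A, and no functional group lies between them that could pass stereochemical information from one to the other. The sensitive points are the pyridylic C8 alcohol (oxidation or elimination, and aromatisation of ring B to a quinoline once C5=C6 is unsaturated), the ambident pyridone (N against O) and the tertiary benzylic-type C5–H. The difficulty is therefore twofold: a pentasubstituted pyridone whose methyl, methoxy and oxygen must be placed without ambiguity, and two remote stereocentres. The strategy rests on reading ring A as three small pieces: allene 6 supplies C3 (with its methoxy group), C4 and C4a, nitrile 7 supplies N1, C2 and the methyl group, and acid 4 supplies C8a and, as its α-carbon, the oxygenated stereocentre C8.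

## Retrosynthetic reasoning

**26 back to 24.** The two oxygen functions are unmasked last: the silyl ether at C8 (26 from 25) and the benzyl ether at C4 (25 from 24). The benzyl group holds ring A as a plain pyridine through the organometallic steps. The silyl group keeps the pyridylic alcohol from eliminating and makes it a bulky, non-coordinating substituent for the reduction. The two are removed independently, hydrogenolysis first so that the free C8 alcohol never meets a metal catalyst.

**24 back to 23.** C5 carries no heteroatom, so it is created by adding hydrogen across a C5=C6 double bond. This leaves the stereocentre to the end, where the C8 silyloxy group already in ring B and a chiral iridium P,N catalyst can both steer hydrogen to the same face. Delivery anti to the C8 oxygen gives the cis relationship, which is 5S.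

**23 back to 22.** The C5=C6 bond is cut by ring-closing metathesis. Both alkenes hang from neighbouring ring carbons (C4a and C8a), so the closure is a six-membered one. C6 and C7 are the inner carbons of the allyl group that acid 4 already carries; its terminal carbon is lost.

**22 back to 15 and 19.** The C4a–C5 bond joins an sp2 ring carbon to a 1,1-disubstituted alkene and is made by cross-coupling. The ring is used as the nucleophile (iodide 15 through the magnesium and zinc species 20 and 21) and bromoalkene 19 as the electrophile. The reverse polarity would generate an arylpalladium species from 15 with its own terminal alkene placed for a 5-exo insertion. It would also need an extra step to make an alkenylboron reagent.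

**15 back to 13.** The C4a–I bond and the O-benzyl bond are removed in turn (15 from 14, 14 from 13). In pyridinol 13 the only ring C–H is C4a, ortho to the hydroxyl, so electrophilic iodination has one place to go.

**13 back to 11.** The C4a–C8a bond is cut to give the open-chain β-keto enamide 11. Forward, the methyl ketone carbon attacks the amide carbonyl in an aldol-type condensation, and aromatisation drives it (via the silyl ether 12).

**11 back to 6, 7 and 4.** The C2–C3 and N1–C8a bonds are cut together. Forward, metalated 6 (8) adds to nitrile 7 to give 9, and acid 4 then delivers its acyl group to nitrogen through the enol ester 10. This is the step that fixes the place of every ring A substituent.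

**Starting materials.** Acid 4 comes from the amino acid 1 by deamination with retention (2) and silylation (via 3). Allene 6 is the base-isomerised form of propargyl ether 5. Bromoalkene 19 is made by joining bromide 16 (as its Grignard reagent 18) to dibromide 17.

## Alternatives that were turned down

**Alternative 1:** intramolecular radical acylation of a pyridinium ion.
- Disconnection: the C8–C8a bond; ring B is closed onto an intact pyridine.
- Forward key step: (4S)-4-(4-chloro-5-methoxy-6-methylpyridin-3-yl)-9-phenylnonanal A2, with t-BuOOH and FeSO4 in CF3CO2H, would give an acyl radical. It adds to the one free α-carbon of the protonated ring, and rearomatisation gives (5S)-4-chloro-3-methoxy-2-methyl-5-(5-phenylpentyl)-6,7-dihydroquinolin-8(5H)-one A1.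
- For it: no leaving group is needed at C8a, the polarity is matched (nucleophilic radical, electron-poor ring), and the regiochemistry is clear because the other α-carbon carries the methyl group. C5 is set in an open chain, independently of C8.
- Against it: A2 needs its own multistep pyridine synthesis, with an asymmetric C–C bond formation next to a hindered ring carbon. The oxyl radicals can abstract the tertiary pyridylic C5–H, which would erase that stereocentre, and the benzylic CH2 of the chain is also exposed. After closure the C8 ketone has to be reduced cis to a remote C5 substituent, which needs reagent control, and the C4 chloride must still be exchanged for oxygen.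
- Comparison: it is stronger in avoiding metathesis and the hydrogenation of a hindered alkene. The chosen route offers instead a two-step assembly of the fully substituted ring A and takes C8 from the chiral pool, so only one stereocentre has to be created.

**Alternative 2:** intramolecular nitrile oxide cycloaddition, isoxazole as a masked pyridone.
- Disconnection: ring A is traced to an isoxazole (a masked β-amino enone), and this ring and ring B to an open-chain nitro alkyne; the bonds made are C4a–C8a and O–C4.
- Forward key step: tert-butyl(dimethyl){[(2R,5S)-8,9,9-trimethoxy-1-nitro-5-(5-phenylpentyl)dec-6-yn-2-yl]oxy}silane A4 would be dehydrated with PhNCO and Et3N to the nitrile oxide. This adds to the tethered internal alkyne to give (4S,7R)-7-(tert-butyldimethylsilyloxy)-4-(5-phenylpentyl)-3-(1,2,2-trimethoxypropyl)-4,5,6,7-tetrahydro-2,1-benzoxazole A3. N–O reduction, ketal hydrolysis and condensation would then give the pyridone.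
- For it: one event closes two rings with tether-fixed regiochemistry, and both stereocentres are set in open-chain precursors, so no late stereoselective reduction is needed.
- Against it: A4 is a long, densely functionalised chain (nitromethyl carbinol, propargylic stereocentre, α-methoxy ketal). Its β-silyloxy nitroalkane unit can lose silanol by an E1cB path under the same amine base that forms the dipole. Dimerisation of the nitrile oxide competes if addition to the hindered alkyne is slow. Three more operations are needed to unmask the pyridone, and the CH(OMe) carbon is carried as a stereoisomer mixture.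
- Comparison: it is stronger on stereocontrol at C5. The chosen route is much shorter to its key precursor, which comes from three small molecules.

**Alternative 3:** rhodium-catalysed C–H annulation of an unsaturated oxime ester with an ynol ether.
- Disconnection: ring A is cut at C3–C4 and N1–C2.
- Forward key step: (3S,6R)-2-[(benzyloxy)methylidene]-6-(tert-butyldimethylsilyloxy)-3-(5-phenylpentyl)cyclohexan-1-one O-pivaloyl oxime A6 and 1-methoxypropyne A7, with [Cp*RhCl2]2 and CsOPiv. Trivalent rhodium would metalate the vinylic C4–H, the alkyne would insert, and C–N bond formation with N–O cleavage would give (5S,8R)-4-(benzyloxy)-8-(tert-butyldimethylsilyloxy)-3-methoxy-2-methyl-5-(5-phenylpentyl)-5,6,7,8-tetrahydroquinoline A5, the same structure as 24.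
- For it: it is the most convergent plan, ring B with both stereocentres is made by ordinary cyclohexanone chemistry, and the annulation is redox-neutral and ends two deprotections from 26.
- Against it: the insertion must place the methoxy-bearing alkyne carbon on C4. The polarisation of a donor-substituted alkyne tends to send the metal, and hence nitrogen, to the heteroatom-bearing carbon, which would give the 2-methoxy-3-methyl isomer. The enol ether geometry and the oxime geometry (acyloxy group towards the C8 silyloxy substituent) both have to suit metalation. The α-oxygenated oxime stereocentre C8 can epimerise under carboxylate base with heating, and A7 is volatile and labile.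
- Comparison: it is stronger in convergence and in the length of the endgame. The chosen route offers regiochemical certainty, because the origin of each ring atom is fixed by the mechanism and no isomeric pyridine can form.

Key step: step 4

Remark on the chemistry: D-allylglycine (1) is taken as a commercial chiral-pool material, and 26 is drawn as its 4(1H)-pyridone tautomer.

## Route

Step 1
Reactants: 1 D-allylglycine, (2R)-2-aminopent-4-enoic acid
Product: 2 (2R)-2-hydroxypent-4-enoic acid
Conditions: NaNO2, 1 M H2SO4 (aq), 0 °C → rt
Reagents that add atoms: water, O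
Why: Diazotisation of an α-amino acid; the carboxylate displaces N2 to an α-lactone that water reopens at the α-carbon, so two inversions should return the (R) configuration (deamination with net retention).

Step 2
Reactants: 2 (2R)-2-hydroxypent-4-enoic acid
Product: 4 (2R)-2-(tert-butyldimethylsilyloxy)pent-4-enoic acid, via silyl ester 3 (not isolated)
Conditions: TBSCl, imidazole, DMF, rt; then K2CO3, MeOH/THF/H2O, rt; 1 M HCl to pH 4
Reagents that add atoms: tert-butyldimethylsilyl chloride (TBSCl), CC(C)(C)[Si](C)(C)Cl
Why: Exhaustive silylation followed by selective solvolysis of the much more labile silyl ester should leave the secondary silyl ether; neither stage touches the stereocentre.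

Step 3
Reactants: 5 methyl propargyl ether (3-methoxyprop-1-yne)
Product: 6 methoxyallene (1-methoxypropa-1,2-diene)
Conditions: KOtBu (cat.), neat, 70 °C, then distillation
Reagents that add atoms: none
Why: Base-catalysed propargyl-to-allenyl isomerisation; the alkoxyallene is favoured under catalytic alkoxide and is distilled from the mixture.

Step 4
Reactants: 6 methoxyallene; 7 acetonitrile; 4 (2R)-2-(tert-butyldimethylsilyloxy)pent-4-enoic acid
Product: 11 (2R)-2-(tert-butyldimethylsilyloxy)-N-[(2E)-3-methoxy-4-oxopent-2-en-2-yl]pent-4-enamide, via 1-lithio-1-methoxyallene 8 (not isolated), via lithium ketimide 9 (not isolated), via dienyl ester 10 (not isolated)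
Conditions: 6 (1.1 equiv), n-BuLi (1.0 equiv), Et2O, −40 °C; 7 (1.0 equiv), −78 °C, 4 h; 4 (3.0 equiv), −78 °C → rt, 16 h; aq. NaHCO3 work-up (excess 4 recovered from the aqueous phase)
Reagents that add atoms: none
Why: n-BuLi removes the proton on the oxygen-bearing carbon of 6, and the resulting 8 adds through that carbon to the nitrile carbon of 7, forming C2–C3 and the lithium ketimide 9. One equivalent of 4 protonates nitrogen; a second protonates the azatriene, whose central allene carbon then takes up the carboxylate to give the enol ester 10, a primary enamine with the acyloxy group in a 1,5 relationship to nitrogen. A six-membered O-to-N acyl shift forms N1–C8a and turns the allene terminus into the methyl ketone carbon (the later C4a), giving 11. The closest known reaction type is the three-component coupling of lithiated alkoxyallenes, nitriles and carboxylic acids to β-keto enamides, which includes O-protected α-hydroxy acids. No ring is closed and no stereocentre is created; the enamide alkene should form with NH syn to the ketone (internal hydrogen bond), the geometry the later cyclisation needs. The step needs addition to the nitrile in preference to removal of an α-proton from 7: low temperature in Et2O and the lower basicity of 8 compared with an alkyllithium favour addition, and any loss falls on the two cheap components. It needs N-acylation, which the intramolecular transfer within 10 secures, and it needs retention at the α-carbon of 4, which is favoured because the acid reacts as its carboxylate and no strong base remains after the quench.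

Step 5
Reactants: 11 (2R)-2-(tert-butyldimethylsilyloxy)-N-[(2E)-3-methoxy-4-oxopent-2-en-2-yl]pent-4-enamide
Product: 13 2-[(1R)-1-(tert-butyldimethylsilyloxy)but-3-en-1-yl]-5-methoxy-6-methylpyridin-4-ol, via 4-silyloxypyridine 12 (not isolated)
Conditions: TMSOTf (4 equiv), Et3N (5 equiv), ClCH2CH2Cl, 80 °C; aq. NH4Cl work-up
Reagents that add atoms: none
Why: The silyl triflate and amine convert the methyl ketone into its silyl enol ether and the amide into an O-silyl imidate; intramolecular aldol-type attack of C4a on C8a and loss of silanol aromatise to 12, which is hydrolysed on work-up (the known cyclocondensation of β-keto enamides). The C8 silyl ether and its configuration should survive, since the α-proton of a silyl imidate is far less acidic than the ketone methyl group.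

Step 6
Reactants: 13 2-[(1R)-1-(tert-butyldimethylsilyloxy)but-3-en-1-yl]-5-methoxy-6-methylpyridin-4-ol
Product: 14 2-[(1R)-1-(tert-butyldimethylsilyloxy)but-3-en-1-yl]-3-iodo-5-methoxy-6-methylpyridin-4-ol
Conditions: NIS (1.05 equiv), DMF, 0 °C → rt, dark
Reagents that add atoms: N-iodosuccinimide (NIS), O=C1CCC(=O)N1I
Why: Electrophilic iodination of an electron-rich 4-pyridinol; the iodinated carbon is the only ring C–H and is ortho to the hydroxyl, and without acid activation NIS should leave the terminal alkene alone.

Step 7
Reactants: 14 2-[(1R)-1-(tert-butyldimethylsilyloxy)but-3-en-1-yl]-3-iodo-5-methoxy-6-methylpyridin-4-ol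
Product: 15 4-(benzyloxy)-2-[(1R)-1-(tert-butyldimethylsilyloxy)but-3-en-1-yl]-3-iodo-5-methoxy-6-methylpyridine
Conditions: BnBr (1.3 equiv), Ag2CO3 (1.0 equiv), toluene, 60 °C, dark
Reagents that add atoms: benzyl bromide (BnBr), BrCc1ccccc1
Why: O-Alkylation of an ambident pyridinol; both carbons next to nitrogen are substituted (one by a branched silyloxyalkyl group) and the silver salt favours reaction at oxygen, so the 4-benzyloxypyridine should dominate.

Step 8
Reactants: 16 (4-bromobutyl)benzene; 17 2,3-dibromoprop-1-ene
Product: 19 2-bromo-7-phenylhept-1-ene, via 4-phenylbutylmagnesium bromide 18 (not isolated)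
Conditions: Mg, THF, rt → 40 °C; then 17 (1.2 equiv), CuI (5 mol%), THF, −10 °C → rt
Reagents that add atoms: none
Why: Copper-catalysed allylic substitution by a primary Grignard reagent; the SN2 and SN2′ paths give the same product and the vinylic bromide is inert under these conditions.

Step 9
Reactants: 15 4-(benzyloxy)-2-[(1R)-1-(tert-butyldimethylsilyloxy)but-3-en-1-yl]-3-iodo-5-methoxy-6-methylpyridine; 19 2-bromo-7-phenylhept-1-ene
Product: 22 4-(benzyloxy)-2-[(1R)-1-(tert-butyldimethylsilyloxy)but-3-en-1-yl]-5-methoxy-6-methyl-3-(7-phenylhept-1-en-2-yl)pyridine, via pyridylmagnesium chloride 20 (not isolated), via pyridylzinc chloride 21 (not isolated)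
Conditions: iPrMgCl·LiCl (1.1 equiv), THF, −40 °C; ZnCl2 (1.2 equiv), −40 °C → rt; 19 (1.3 equiv), Pd(OAc)2 (5 mol%), SPhos (10 mol%), THF, 55 °C
Reagents that add atoms: none
Why: Iodine–magnesium exchange, transmetalation to zinc and Negishi coupling form C4a–C5; zerovalent palladium inserts into the alkenyl bromide, so no arylpalladium species with the tethered alkene in reach is formed. The bulky biarylphosphine should allow coupling at the doubly ortho-substituted zinc centre.

Step 10
Reactants: 22 4-(benzyloxy)-2-[(1R)-1-(tert-butyldimethylsilyloxy)but-3-en-1-yl]-5-methoxy-6-methyl-3-(7-phenylhept-1-en-2-yl)pyridine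
Product: 23 (8R)-4-(benzyloxy)-8-(tert-butyldimethylsilyloxy)-3-methoxy-2-methyl-5-(5-phenylpentyl)-7,8-dihydroquinoline
Conditions: second-generation Grubbs catalyst (H2IMes)(PCy3)Cl2Ru=CHPh (5–10 mol%), toluene (0.005 M), 80 °C
Reagents that add atoms: none
Why: Ring-closing metathesis to a six-membered trisubstituted cycloalkene; initiation at the unhindered allyl terminus is followed by closure onto the 1,1-disubstituted alkene, driven by loss of ethene. The pyridine nitrogen is flanked on both sides and should bind ruthenium only weakly.

Step 11
Reactants: 23 (8R)-4-(benzyloxy)-8-(tert-butyldimethylsilyloxy)-3-methoxy-2-methyl-5-(5-phenylpentyl)-7,8-dihydroquinoline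
Product: 24 (5S,8R)-4-(benzyloxy)-8-(tert-butyldimethylsilyloxy)-3-methoxy-2-methyl-5-(5-phenylpentyl)-5,6,7,8-tetrahydroquinoline
Conditions: [Ir(cod)((S)-tBu-PHOX)]BArF (2 mol%) or its (R) antipode, whichever is matched, H2 (50 bar), CH2Cl2, rt
Reagents that add atoms: none
Why: Asymmetric hydrogenation of an unfunctionalised, aryl-conjugated trisubstituted alkene by a cationic monovalent iridium P,N complex. Hydrogen is to be delivered to the C5=C6 face opposite the C8 silyloxy group, which puts the chain cis to the C8 oxygen and sets C5 as S; the ligand antipode whose preference coincides with this substrate bias is chosen by running both. The benzyl and silyl ethers and the phenyl ring are inert to this catalyst.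

Step 12
Reactants: 24 (5S,8R)-4-(benzyloxy)-8-(tert-butyldimethylsilyloxy)-3-methoxy-2-methyl-5-(5-phenylpentyl)-5,6,7,8-tetrahydroquinoline
Product: 25 (5S,8R)-8-(tert-butyldimethylsilyloxy)-3-methoxy-2-methyl-5-(5-phenylpentyl)-5,6,7,8-tetrahydroquinolin-4(1H)-one
Conditions: H2 (1 atm), palladium on carbon (Pd/C, 10 wt%), EtOAc/EtOH, rt
Reagents that add atoms: none
Why: Hydrogenolysis of an aryl benzyl ether; the freed 4-hydroxypyridine tautomerises to the 4(1H)-pyridone, and neutral conditions at 1 atm should leave the C8 silyl ether and both rings untouched.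

Step 13
Reactants: 25 (5S,8R)-8-(tert-butyldimethylsilyloxy)-3-methoxy-2-methyl-5-(5-phenylpentyl)-5,6,7,8-tetrahydroquinolin-4(1H)-one
Product: 26 (5S,8R)-8-hydroxy-3-methoxy-2-methyl-5-(5-phenylpentyl)-5,6,7,8-tetrahydroquinolin-4(1H)-one
Conditions: HF·pyridine, THF, 0 °C → rt
Reagents that add atoms: none
Why: Fluoride cleavage of a secondary silyl ether under buffered conditions; only the O–Si bond is broken, so both stereocentres are untouched.

## Compound list

1 | D-allylglycine, (2R)-2-aminopent-4-enoic acid | OC(=O)[C@H](N)CC=C | starting material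
2 | (2R)-2-hydroxypent-4-enoic acid | OC(=O)[C@H](O)CC=C | intermediate
3 | tert-butyldimethylsilyl (2R)-2-(tert-butyldimethylsilyloxy)pent-4-enoate | CC(C)(C)[Si](C)(C)OC(=O)[C@H](O[Si](C)(C)C(C)(C)C)CC=C | intermediate
4 | (2R)-2-(tert-butyldimethylsilyloxy)pent-4-enoic acid | OC(=O)[C@H](O[Si](C)(C)C(C)(C)C)CC=C | intermediate
5 | methyl propargyl ether (3-methoxyprop-1-yne) | COCC#C | starting material
6 | methoxyallene (1-methoxypropa-1,2-diene) | COC=C=C | intermediate
7 | acetonitrile | CC#N | starting material
8 | 1-lithio-1-methoxypropa-1,2-diene | [Li]C(OC)=C=C | intermediate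
9 | lithium (3-methoxypenta-3,4-dien-2-ylidene)azanide | CC(=N[Li])C(OC)=C=C | intermediate
10 | (3E)-4-amino-3-methoxypenta-1,3-dien-2-yl (2R)-2-(tert-butyldimethylsilyloxy)pent-4-enoate | C=C(OC(=O)[C@H](O[Si](C)(C)C(C)(C)C)CC=C)/C(OC)=C(/C)N | intermediate
11 | (2R)-2-(tert-butyldimethylsilyloxy)-N-[(2E)-3-methoxy-4-oxopent-2-en-2-yl]pent-4-enamide | CC(=O)/C(OC)=C(/C)NC(=O)[C@H](O[Si](C)(C)C(C)(C)C)CC=C | intermediate
12 | 2-[(1R)-1-(tert-butyldimethylsilyloxy)but-3-en-1-yl]-5-methoxy-6-methyl-4-(trimethylsilyloxy)pyridine | COc1c(C)nc(cc1O[Si](C)(C)C)[C@H](O[Si](C)(C)C(C)(C)C)CC=C | intermediate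
13 | 2-[(1R)-1-(tert-butyldimethylsilyloxy)but-3-en-1-yl]-5-methoxy-6-methylpyridin-4-ol | COc1c(C)nc(cc1O)[C@H](O[Si](C)(C)C(C)(C)C)CC=C | intermediate
14 | 2-[(1R)-1-(tert-butyldimethylsilyloxy)but-3-en-1-yl]-3-iodo-5-methoxy-6-methylpyridin-4-ol | COc1c(C)nc(c(I)c1O)[C@H](O[Si](C)(C)C(C)(C)C)CC=C | intermediate
15 | 4-(benzyloxy)-2-[(1R)-1-(tert-butyldimethylsilyloxy)but-3-en-1-yl]-3-iodo-5-methoxy-6-methylpyridine | COc1c(C)nc(c(I)c1OCc2ccccc2)[C@H](O[Si](C)(C)C(C)(C)C)CC=C | intermediate
16 | (4-bromobutyl)benzene | BrCCCCc1ccccc1 | starting material
17 | 2,3-dibromoprop-1-ene | C=C(Br)CBr | starting material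
18 | 4-phenylbutylmagnesium bromide | Br[Mg]CCCCc1ccccc1 | intermediate
19 | 2-bromo-7-phenylhept-1-ene | C=C(Br)CCCCCc1ccccc1 | intermediate
20 | {4-(benzyloxy)-2-[(1R)-1-(tert-butyldimethylsilyloxy)but-3-en-1-yl]-5-methoxy-6-methylpyridin-3-yl}magnesium chloride | COc1c(C)nc(c([Mg]Cl)c1OCc2ccccc2)[C@H](O[Si](C)(C)C(C)(C)C)CC=C | intermediate
21 | {4-(benzyloxy)-2-[(1R)-1-(tert-butyldimethylsilyloxy)but-3-en-1-yl]-5-methoxy-6-methylpyridin-3-yl}zinc chloride | COc1c(C)nc(c([Zn]Cl)c1OCc2ccccc2)[C@H](O[Si](C)(C)C(C)(C)C)CC=C | intermediate
22 | 4-(benzyloxy)-2-[(1R)-1-(tert-butyldimethylsilyloxy)but-3-en-1-yl]-5-methoxy-6-methyl-3-(7-phenylhept-1-en-2-yl)pyridine | COc1c(C)nc(c(C(=C)CCCCCc2ccccc2)c1OCc3ccccc3)[C@H](O[Si](C)(C)C(C)(C)C)CC=C | intermediate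
23 | (8R)-4-(benzyloxy)-8-(tert-butyldimethylsilyloxy)-3-methoxy-2-methyl-5-(5-phenylpentyl)-7,8-dihydroquinoline | COc1c(C)nc2c(c1OCc3ccccc3)C(CCCCCc4ccccc4)=CC[C@H]2O[Si](C)(C)C(C)(C)C | intermediate
24 | (5S,8R)-4-(benzyloxy)-8-(tert-butyldimethylsilyloxy)-3-methoxy-2-methyl-5-(5-phenylpentyl)-5,6,7,8-tetrahydroquinoline | COc1c(C)nc2c(c1OCc3ccccc3)[C@@H](CCCCCc4ccccc4)CC[C@H]2O[Si](C)(C)C(C)(C)C | intermediate
25 | (5S,8R)-8-(tert-butyldimethylsilyloxy)-3-methoxy-2-methyl-5-(5-phenylpentyl)-5,6,7,8-tetrahydroquinolin-4(1H)-one | COc1c(C)[nH]c2c(c1=O)[C@@H](CCCCCc3ccccc3)CC[C@H]2O[Si](C)(C)C(C)(C)C | intermediate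
26 | (5S,8R)-8-hydroxy-3-methoxy-2-methyl-5-(5-phenylpentyl)-5,6,7,8-tetrahydroquinolin-4(1H)-one | COc1c(C)[nH]c2c(c1=O)[C@@H](CCCCCc1ccccc1)CC[C@H]2O | target

## Step count and least certain steps

Total: 13 steps. Longest linear sequence: 11 steps (steps 1, 2, 4, 5, 6, 7, 9, 10, 11, 12 and 13, from 1).

**Step 4 (key step).** The most likely failure is proton transfer from 7 to the allenyllithium 8 in place of addition, which returns both components and lowers conversion. A second risk is partial loss of configuration at the α-carbon of the acyl group while it sits in the activated enol ester 10. The fallback keeps compounds 4 and 11 but makes the enamide by stepwise N-acylation. Acetylacetone is converted by diazo transfer (4-acetamidobenzenesulfonyl azide, Et3N, MeCN) into 3-diazopentane-2,4-dione F1. O–H insertion into methanol (Rh2(OAc)4 cat.) gives 3-methoxypentane-2,4-dione F2, and NH4OAc in MeOH gives (3E)-4-amino-3-methoxypent-3-en-2-one F3. The fallback sets out from acid 4, which is turned under neutral conditions (1-chloro-N,N,2-trimethylprop-1-en-1-amine, CH2Cl2, 0 °C) into (2R)-2-(tert-butyldimethylsilyloxy)pent-4-enoyl chloride F4. N-Acylation of F3 with F4 (pyridine, CH2Cl2, 0 °C) comes back to the route at 11.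

**Step 9.** Transmetalation and reductive elimination at a ring carbon flanked by the benzyloxy group and the branched silyloxyalkyl group may be slow, so that protodemetalation of 20 or 21 on work-up takes over. The fallback replaces the cross-coupling by acylation and methylenation. 6-Phenylhexanoic acid is converted (carbonyldiimidazole, MeNHOMe·HCl) into N-methoxy-N-methyl-6-phenylhexanamide F5. The fallback sets out from 15: the Grignard species 20, made as in step 9, is added to F5 to give 1-{4-(benzyloxy)-2-[(1R)-1-(tert-butyldimethylsilyloxy)but-3-en-1-yl]-5-methoxy-6-methylpyridin-3-yl}-6-phenylhexan-1-one F6. Wittig methylenation with methylidenetriphenylphosphorane F7 (from Ph3PCH3Br and KOtBu, THF, reflux) comes back to the route at 22.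

**Step 10.** The hindered 1,1-disubstituted alkene may fail to engage, leaving dimerisation at the allyl terminus. Ruthenium hydride species may also move the double bond, and loss of silanol from C8 with aromatisation of ring B is possible on prolonged heating. The fallback closes ring B at C4a–C5 and sets out from 15:
- Hydroboration–oxidation of the terminal alkene (9-BBN, then NaBO3) gives (4R)-4-[4-(benzyloxy)-3-iodo-5-methoxy-6-methylpyridin-2-yl]-4-(tert-butyldimethylsilyloxy)butan-1-ol F8.
- Dess–Martin oxidation gives (4R)-4-[4-(benzyloxy)-3-iodo-5-methoxy-6-methylpyridin-2-yl]-4-(tert-butyldimethylsilyloxy)butanal F9.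
- Intramolecular Nozaki–Hiyama–Kishi addition (CrCl2, NiCl2 cat., DMF) gives (8R)-4-(benzyloxy)-8-(tert-butyldimethylsilyloxy)-3-methoxy-2-methyl-5,6,7,8-tetrahydroquinolin-5-ol F10 as a mixture at C5.
- A second Dess–Martin oxidation gives (8R)-4-(benzyloxy)-8-(tert-butyldimethylsilyloxy)-3-methoxy-2-methyl-7,8-dihydroquinolin-5(6H)-one F11.
- Addition of 5-phenylpentylmagnesium bromide F12 (from (5-bromopentyl)benzene and Mg) in the presence of CeCl3 gives (8R)-4-(benzyloxy)-8-(tert-butyldimethylsilyloxy)-3-methoxy-2-methyl-5-(5-phenylpentyl)-5,6,7,8-tetrahydroquinolin-5-ol F13.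
- Dehydration with the Burgess reagent comes back to the route at 23. Any exocyclic alkene isomer would converge on the same saturated skeleton in the reduction.

**Step 11.** The risks are poor facial selectivity, if the catalyst preference and the substrate bias do not reinforce each other, and low turnover at an alkene crowded by the C4 benzyloxy group. The fallback hands stereocontrol from the catalyst to the substrate. It sets out from 23: heterogeneous hydrogenation (H2, 1–3 atm, Pd/C, EtOAc) should add hydrogen to the face away from the bulky C8 silyloxy group and cleave the benzyl ether in the same operation, so that it comes back to the route at 25, one step further on.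

## Further compounds

F1 | step 4 | 3-diazopentane-2,4-dione | CC(=O)C(=[N+]=[N-])C(C)=O
F2 | step 4 | 3-methoxypentane-2,4-dione | CC(=O)C(OC)C(C)=O
F3 | step 4 | (3E)-4-amino-3-methoxypent-3-en-2-one | CC(=O)/C(OC)=C(/C)N
F4 | step 4 | (2R)-2-(tert-butyldimethylsilyloxy)pent-4-enoyl chloride | ClC(=O)[C@H](O[Si](C)(C)C(C)(C)C)CC=C
F5 | step 9 | N-methoxy-N-methyl-6-phenylhexanamide | CON(C)C(=O)CCCCCc1ccccc1
F6 | step 9 | 1-{4-(benzyloxy)-2-[(1R)-1-(tert-butyldimethylsilyloxy)but-3-en-1-yl]-5-methoxy-6-methylpyridin-3-yl}-6-phenylhexan-1-one | COc1c(C)nc(c(C(=O)CCCCCc2ccccc2)c1OCc3ccccc3)[C@H](O[Si](C)(C)C(C)(C)C)CC=C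
F7 | step 9 | methylidenetriphenylphosphorane | C=P(c1ccccc1)(c1ccccc1)c1ccccc1
F8 | step 10 | (4R)-4-[4-(benzyloxy)-3-iodo-5-methoxy-6-methylpyridin-2-yl]-4-(tert-butyldimethylsilyloxy)butan-1-ol | COc1c(C)nc(c(I)c1OCc2ccccc2)[C@H](O[Si](C)(C)C(C)(C)C)CCCO
F9 | step 10 | (4R)-4-[4-(benzyloxy)-3-iodo-5-methoxy-6-methylpyridin-2-yl]-4-(tert-butyldimethylsilyloxy)butanal | COc1c(C)nc(c(I)c1OCc2ccccc2)[C@H](O[Si](C)(C)C(C)(C)C)CCC=O
F10 | step 10 | (8R)-4-(benzyloxy)-8-(tert-butyldimethylsilyloxy)-3-methoxy-2-methyl-5,6,7,8-tetrahydroquinolin-5-ol | COc1c(C)nc2c(c1OCc3ccccc3)C(O)CC[C@H]2O[Si](C)(C)C(C)(C)C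
F11 | step 10 | (8R)-4-(benzyloxy)-8-(tert-butyldimethylsilyloxy)-3-methoxy-2-methyl-7,8-dihydroquinolin-5(6H)-one | COc1c(C)nc2c(c1OCc3ccccc3)C(=O)CC[C@H]2O[Si](C)(C)C(C)(C)C
F12 | step 10 | 5-phenylpentylmagnesium bromide | Br[Mg]CCCCCc1ccccc1
F13 | step 10 | (8R)-4-(benzyloxy)-8-(tert-butyldimethylsilyloxy)-3-methoxy-2-methyl-5-(5-phenylpentyl)-5,6,7,8-tetrahydroquinolin-5-ol | COc1c(C)nc2c(c1OCc3ccccc3)C(O)(CCCCCc4ccccc4)CC[C@H]2O[Si](C)(C)C(C)(C)C
F0 | step 11 | none | none
A1 | alternative 1 | (5S)-4-chloro-3-methoxy-2-methyl-5-(5-phenylpentyl)-6,7-dihydroquinolin-8(5H)-one | COc1c(C)nc2c(c1Cl)[C@@H](CCCCCc1ccccc1)CCC2=O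
A2 | alternative 1 | (4S)-4-(4-chloro-5-methoxy-6-methylpyridin-3-yl)-9-phenylnonanal | COc1c(C)ncc(c1Cl)[C@@H](CCCCCc1ccccc1)CCC=O
A3 | alternative 2 | (4S,7R)-7-(tert-butyldimethylsilyloxy)-4-(5-phenylpentyl)-3-(1,2,2-trimethoxypropyl)-4,5,6,7-tetrahydro-2,1-benzoxazole | COC(c1onc2c1[C@@H](CCCCCc1ccccc1)CC[C@H]2O[Si](C)(C)C(C)(C)C)C(C)(OC)OC
A4 | alternative 2 | tert-butyl(dimethyl){[(2R,5S)-8,9,9-trimethoxy-1-nitro-5-(5-phenylpentyl)dec-6-yn-2-yl]oxy}silane | COC(C#C[C@@H](CCCCCc1ccccc1)CC[C@H](C[N+](=O)[O-])O[Si](C)(C)C(C)(C)C)C(C)(OC)OC
A5 | alternative 3 | (5S,8R)-4-(benzyloxy)-8-(tert-butyldimethylsilyloxy)-3-methoxy-2-methyl-5-(5-phenylpentyl)-5,6,7,8-tetrahydroquinoline | COc1c(C)nc2c(c1OCc1ccccc1)[C@@H](CCCCCc1ccccc1)CC[C@H]2O[Si](C)(C)C(C)(C)C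
A6 | alternative 3 | (3S,6R)-2-[(benzyloxy)methylidene]-6-(tert-butyldimethylsilyloxy)-3-(5-phenylpentyl)cyclohexan-1-one O-pivaloyl oxime | CC(C)(C)C(=O)ON=C1C(=COCc2ccccc2)[C@@H](CCCCCc2ccccc2)CC[C@H]1O[Si](C)(C)C(C)(C)C
A7 | alternative 3 | 1-methoxypropyne | CC#COC
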